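The tetrasubstituted olefin C-3=C-3a (phenalene numbering) lies between the ring A carbon C-9b and the stereocentre C-2, so both flanking bonds, C-3a–C-9b and C-2–C-3, are made by adding these two carbons across an alkyne. One palladium domino closes rings B and C: an aryl triflate at C-9b carbopalladates a tethered arylalkyne, the alkenylpalladium then inserts a (Z)-trisubstituted olefin, and chain-walking to a homoallylic carbinol releases the C-3' ketone. The precursor is a ten-membered diaryl ether macrocycle made by ring-closing metathesis; its benzylic centre C-1, set by an aromatic Claisen rearrangement, controls C-2, and the olefin geometry fixes C-1'.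

Key step: step 13

Remark: labels follow the phenalene numbering of the target. C-1 = ring B CH(CH3), C-2 = adjacent CH, C-3 = aryl-bearing olefin carbon, C-3a and C-9b = ring-fusion carbons, C-4/C-5/C-6 = enol, CH and carbonyl carbons of ring C, C-6a to C-9b = ring A (oxygen on C-7 and C-9). C-1', C-2', C-3' = the CH(CH3)–CH2–C(=O) bridge from C-2 to ring D (aryl ketone ring). Ring E = 2,6-dioxygenated phenyl on C-3. MOM = methoxymethyl. The target is (1R,2R,1'S).

Assumption: (2R,3E)-pent-3-en-2-ol (6) is bought enantiopure; otherwise it is obtained from the commercial racemate by lipase resolution.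

Step 1
Reactants: 1 2-fluoro-6-hydroxybenzaldehyde
Product: 2 2-fluoro-6-(methoxymethoxy)benzaldehyde
Conditions: MOMCl, i-Pr2NEt, CH2Cl2, 0 °C to rt
Reagents that add atoms: chloromethyl methyl ether, COCCl
Why: O-alkylation of the phenol (MOM ether formation) should mask the hydroxyl group, which as a phenoxide would deactivate the ring in the following SNAr step.

Step 2
Reactants: 2 2-fluoro-6-(methoxymethoxy)benzaldehyde; 3 2,4,6-trihydroxyacetophenone
Product: 4 2-(4-acetyl-3,5-dihydroxyphenoxy)-6-(methoxymethoxy)benzaldehyde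
Conditions: K2CO3 (1.1 equiv), DMF, 80 °C
Reagents that add atoms: none
Why: SNAr displacement of the fluoride activated by the ortho formyl group should occur at the para hydroxyl of 3, the most acidic one and the only one not held in a hydrogen bond to the acetyl group.

Step 3
Reactants: 4 2-(4-acetyl-3,5-dihydroxyphenoxy)-6-(methoxymethoxy)benzaldehyde
Product: 5 2-[4-acetyl-3-hydroxy-5-(methoxymethoxy)phenoxy]-6-(methoxymethoxy)benzaldehyde
Conditions: MOMCl (1.05 equiv), i-Pr2NEt, CH2Cl2, 0 °C
Reagents that add atoms: chloromethyl methyl ether, COCCl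
Why: MOM ether formation on one of two equivalent hydroxyl groups should stop at the mono-ether, because the remaining hydroxyl is then locked in a hydrogen bond to the acetyl group.

Step 4
Reactants: 5 2-[4-acetyl-3-hydroxy-5-(methoxymethoxy)phenoxy]-6-(methoxymethoxy)benzaldehyde; 6 (2R,3E)-pent-3-en-2-ol
Product: 7 2-{4-acetyl-3-(methoxymethoxy)-5-[(2S,3E)-pent-3-en-2-yloxy]phenoxy}-6-(methoxymethoxy)benzaldehyde
Conditions: PPh3, DIAD, THF, 0 °C to rt
Reagents that add atoms: none
Why: Mitsunobu etherification of the remaining phenol should proceed with SN2 inversion at the carbinol carbon and give the (S)-configured aryl allyl ether.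

Step 5
Reactants: 7 2-{4-acetyl-3-(methoxymethoxy)-5-[(2S,3E)-pent-3-en-2-yloxy]phenoxy}-6-(methoxymethoxy)benzaldehyde
Product: 8 2-{4-acetyl-3-hydroxy-5-(methoxymethoxy)-2-[(2R,3E)-pent-3-en-2-yl]phenoxy}-6-(methoxymethoxy)benzaldehyde
Conditions: PhNEt2, 160 °C
Reagents that add atoms: none
Why: Aromatic Claisen rearrangement to the only free ortho position should pass through a chair transition state with the ether methyl group equatorial, which transfers the (S)-configured C–O centre into the (R)-configured benzylic centre C-1 and leaves an (E)-propenyl group.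

Step 6
Reactants: 8 2-{4-acetyl-3-hydroxy-5-(methoxymethoxy)-2-[(2R,3E)-pent-3-en-2-yl]phenoxy}-6-(methoxymethoxy)benzaldehyde
Product: 9 6-acetyl-3-[2-formyl-3-(methoxymethoxy)phenoxy]-5-(methoxymethoxy)-2-[(2R,3E)-pent-3-en-2-yl]phenyl trifluoromethanesulfonate
Conditions: Tf2O, pyridine, CH2Cl2, 0 °C
Reagents that add atoms: trifluoromethanesulfonic anhydride, O=S(=O)(OS(=O)(=O)C(F)(F)F)C(F)(F)F
Why: O-sulfonylation of the single free phenol should give the aryl triflate at the future C-9b that starts the domino.

Step 7
Reactants: 9 6-acetyl-3-[2-formyl-3-(methoxymethoxy)phenoxy]-5-(methoxymethoxy)-2-[(2R,3E)-pent-3-en-2-yl]phenyl trifluoromethanesulfonate; 10 3-bromo-2-methylprop-1-ene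
Product: 12 6-acetyl-3-[2-(1-hydroxy-3-methylbut-3-en-1-yl)-3-(methoxymethoxy)phenoxy]-5-(methoxymethoxy)-2-[(2R,3E)-pent-3-en-2-yl]phenyl trifluoromethanesulfonate (both carbinol epimers), via 2-methylallylzinc bromide 11 (not isolated)
Conditions: Zn, THF/sat. aq. NH4Cl, rt
Reagents that add atoms: none
Why: Barbier allylation should take place only at the aldehyde, which is far more electrophilic than the di-ortho-substituted aryl ketone, and the unselectively formed carbinol centre is erased in step 13.

Step 8
Reactants: 12 the homoallylic alcohol of step 7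
Product: 13 macrocyclic (Z)-olefin: ten-membered ring made of C-9, C-9a, C-1, the (Z)-C-2=C-1' olefin, C-2', the carbinol C-3', two carbons of ring D and the ether oxygen; ring A keeps acetyl (C-6a), triflate (C-9b) and OMOM (C-7); (1R), both carbinol epimers
Conditions: second-generation Grubbs catalyst (10 mol %), toluene (1 mM), 90 °C
Reagents that add atoms: none
Why: Ring-closing metathesis with loss of propene should give the (Z)-trisubstituted olefin, because a ten-membered ring fused to two benzene rings cannot hold the (E)-isomer.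

Step 9
Reactants: 14 2-iodobenzene-1,3-diol
Product: 15 2-iodo-1,3-bis(methoxymethoxy)benzene
Conditions: MOMCl (2.5 equiv), i-Pr2NEt, CH2Cl2, 0 °C to rt
Reagents that add atoms: chloromethyl methyl ether, COCCl
Why: Double MOM ether formation should protect both phenols of the future ring E.

Step 10
Reactants: 15 2-iodo-1,3-bis(methoxymethoxy)benzene; 16 prop-2-yn-1-ol
Product: 17 3-[2,6-bis(methoxymethoxy)phenyl]prop-2-yn-1-ol
Conditions: PdCl2(PPh3)2, copper monoiodide (CuI), Et3N, THF, 50 °C
Reagents that add atoms: none
Why: Sonogashira coupling of the aryl iodide with the terminal alkyne should install the C-3/C-3a alkyne carbons together with the C-4 carbon.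

Step 11
Reactants: 17 3-[2,6-bis(methoxymethoxy)phenyl]prop-2-yn-1-ol
Product: 18 3-[2,6-bis(methoxymethoxy)phenyl]prop-2-ynal
Conditions: MnO2, CH2Cl2, rt
Reagents that add atoms: none
Why: Oxidation of the activated propargylic alcohol by manganese dioxide should stop cleanly at the ynal.

Step 12
Reactants: 13 macrocyclic (Z)-olefin; 18 3-[2,6-bis(methoxymethoxy)phenyl]prop-2-ynal
Product: 19 aldol adduct: 13 in which the acetyl group has become –C(=O)–CH2–CH(OH)–C≡C–[2,6-bis(methoxymethoxy)phenyl] (C-6, C-5, C-4, C-3a, C-3, ring E); (1R), both epimers at each carbinol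
Conditions: LiHMDS (2.2 equiv), THF, −78 °C; then 18; AcOH, −78 °C
Reagents that add atoms: none
Why: Aldol addition of the lithium enolate of the methyl ketone (the carbinol being carried as its alkoxide) should occur 1,2 at the ynal and give the β-hydroxy ketone tether, whose new carbinol centre is erased in step 14.

Step 13
Reactants: 19 aldol adduct
Product: 21 tetra-MOM ether of the 4,5-dihydro-4-hydroxy form of the target (rings B and C closed, C-3' ketone, C-4 carbinol as both epimers; 1R,2R,1'S), via enol 20 (not isolated)
Conditions: Pd(OAc)2 (10 mol %), 1,3-bis(diphenylphosphino)propane (12 mol %), 1,2,2,6,6-pentamethylpiperidine (2 equiv), DMA, 4 Å molecular sieves, 70 °C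
Reagents that add atoms: none
Why: Oxidative addition of the aryl triflate to zerovalent palladium gives a cationic arylpalladium that adds syn across the tethered alkyne (ring C, 6-exo-dig, C-3a–C-9b bond), the alkenylpalladium then inserts the ring olefin (ring B, 6-exo-trig, C-2–C-3 bond), and the tertiary alkylpalladium at C-1' walks by β-hydride elimination and reinsertion to the carbinol carbon, where release of enol 20 and tautomerisation give the ketone. The closest known reactions are domino alkyne–alkene carbopalladation (Heck) cascades and the redox-relay Heck reaction of alkenyl triflates with trisubstituted homoallylic alcohols. C-2 is set by the existing centre C-1 through allylic 1,3-strain: the C-1 hydrogen eclipses the (Z)-olefin, so the alkenylpalladium, which is tied to ring A, should add to the face anti to the C-1 methyl group (1,2-trans). C-1' is set by the olefin geometry, because syn insertion into the (Z)-olefin followed by chain walking without decomplexation replaces palladium by hydrogen with retention. The step needs exo carbopalladation of the alkyne before any direct Heck reaction and walking towards the carbinol; the first is secured by ring size (the alternative closures are four-membered or 5-endo), the second by the hydroxyl group as the only irreversible exit, and ring E has no ortho hydrogen that could divert the alkenylpalladium.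

Step 14
Reactants: 21 cascade product
Product: 23 tetra-MOM ether of the target (4-hydroxy-6-oxo enol form of ring C), via 1,3-diketone 22 (not isolated)
Conditions: Dess–Martin periodinane, NaHCO3, CH2Cl2, 0 °C to rt
Reagents that add atoms: none
Why: Dess–Martin oxidation of the only free hydroxyl group (allylic, at C-4) should give the 1,3-diketone, which enolises to the vinylogous acid of ring C.

Step 15
Reactants: 23 tetra-MOM ether of the target
Product: 24 target, (1R,2R,1'S)
Conditions: 3 M aq. HCl, THF, 40 °C
Reagents that add atoms: none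
Why: Acid hydrolysis of the four phenolic MOM acetals should release the free phenols of rings A, D and E without touching the diaryl ether, the ketone or the stereocentres.

Compound list
1 | 2-fluoro-6-hydroxybenzaldehyde | O=Cc1c(O)cccc1F | starting material
2 | 2-fluoro-6-(methoxymethoxy)benzaldehyde | COCOc1cccc(F)c1C=O | intermediate
3 | 2,4,6-trihydroxyacetophenone | CC(=O)c1c(O)cc(O)cc1O | starting material
4 | 2-(4-acetyl-3,5-dihydroxyphenoxy)-6-(methoxymethoxy)benzaldehyde | CC(=O)c1c(O)cc(Oc2cccc(OCOC)c2C=O)cc1O | intermediate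
5 | 2-[4-acetyl-3-hydroxy-5-(methoxymethoxy)phenoxy]-6-(methoxymethoxy)benzaldehyde | CC(=O)c1c(O)cc(Oc2cccc(OCOC)c2C=O)cc1OCOC | intermediate
6 | (2R,3E)-pent-3-en-2-ol | C[C@@H](O)/C=C/C | starting material
7 | 2-{4-acetyl-3-(methoxymethoxy)-5-[(2S,3E)-pent-3-en-2-yloxy]phenoxy}-6-(methoxymethoxy)benzaldehyde | CC(=O)c1c(O[C@@H](C)/C=C/C)cc(Oc2cccc(OCOC)c2C=O)cc1OCOC | intermediate
8 | 2-{4-acetyl-3-hydroxy-5-(methoxymethoxy)-2-[(2R,3E)-pent-3-en-2-yl]phenoxy}-6-(methoxymethoxy)benzaldehyde | CC(=O)c1c(O)c([C@H](C)/C=C/C)c(Oc2cccc(OCOC)c2C=O)cc1OCOC | intermediate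
9 | 6-acetyl-3-[2-formyl-3-(methoxymethoxy)phenoxy]-5-(methoxymethoxy)-2-[(2R,3E)-pent-3-en-2-yl]phenyl trifluoromethanesulfonate | CC(=O)c1c(OS(=O)(=O)C(F)(F)F)c([C@H](C)/C=C/C)c(Oc2cccc(OCOC)c2C=O)cc1OCOC | intermediate
10 | 3-bromo-2-methylprop-1-ene | CC(=C)CBr | starting material
11 | 2-methylallylzinc bromide | CC(=C)C[Zn]Br | intermediate (not isolated)
12 | 6-acetyl-3-[2-(1-hydroxy-3-methylbut-3-en-1-yl)-3-(methoxymethoxy)phenoxy]-5-(methoxymethoxy)-2-[(2R,3E)-pent-3-en-2-yl]phenyl trifluoromethanesulfonate, both carbinol epimers | CC(=O)c1c(OS(=O)(=O)C(F)(F)F)c([C@H](C)/C=C/C)c(Oc2cccc(OCOC)c2C(O)CC(C)=C)cc1OCOC | intermediate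
13 | macrocyclic (Z)-olefin (ten-membered diaryl ether ring; acetyl, triflate and two OMOM groups; 1R; both carbinol epimers) | CC(=O)c1c(OS(=O)(=O)C(F)(F)F)c2c(cc1OCOC)Oc1cccc(OCOC)c1C(O)C/C(C)=C\[C@H]2C | intermediate
14 | 2-iodobenzene-1,3-diol | Oc1cccc(O)c1I | starting material
15 | 2-iodo-1,3-bis(methoxymethoxy)benzene | COCOc1cccc(OCOC)c1I | intermediate
16 | prop-2-yn-1-ol | C#CCO | starting material
17 | 3-[2,6-bis(methoxymethoxy)phenyl]prop-2-yn-1-ol | OCC#Cc1c(OCOC)cccc1OCOC | intermediate
18 | 3-[2,6-bis(methoxymethoxy)phenyl]prop-2-ynal | O=CC#Cc1c(OCOC)cccc1OCOC | intermediate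
19 | aldol adduct of 13 and 18 (β-hydroxy ketone with arylalkyne; 1R; epimers at both carbinols) | O=C(CC(O)C#Cc3c(OCOC)cccc3OCOC)c1c(OS(=O)(=O)C(F)(F)F)c2c(cc1OCOC)Oc1cccc(OCOC)c1C(O)C/C(C)=C\[C@H]2C | intermediate
20 | enol of the C-3' ketone 21 | C[C@H]1C=C(O)c2c(OCOC)cccc2Oc2cc(OCOC)c3c4c2[C@H](C)[C@@H]1C(c1c(OCOC)cccc1OCOC)=C4C(O)CC3=O | intermediate (not isolated)
21 | tetra-MOM ether of the 4,5-dihydro-4-hydroxy form of the target (1R,2R,1'S; C-4 epimers) | C[C@H]1CC(=O)c2c(OCOC)cccc2Oc2cc(OCOC)c3c4c2[C@H](C)[C@@H]1C(c1c(OCOC)cccc1OCOC)=C4C(O)CC3=O | intermediate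
22 | tetra-MOM ether of the target, 4,6-diketo form | C[C@H]1CC(=O)c2c(OCOC)cccc2Oc2cc(OCOC)c3c4c2[C@H](C)[C@@H]1C(c1c(OCOC)cccc1OCOC)=C4C(=O)CC3=O | intermediate (not isolated)
23 | tetra-MOM ether of the target, enol form | C[C@H]1CC(=O)c2c(OCOC)cccc2Oc2cc(OCOC)c3c4c2[C@H](C)[C@@H]1C(c1c(OCOC)cccc1OCOC)=C4C(O)=CC3=O | intermediate
24 | CNP0225737.1, (1R,2R,1'S) | C[C@H]1CC(=O)c2c(O)cccc2Oc2cc(O)c3c4c2[C@H](C)[C@@H]1C(c1c(O)cccc1O)=C4C(O)=CC3=O | target

Total step count: 15
Longest linear sequence: 12 steps (steps 1–8 and 12–15)

Steps most likely to fail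

Step 13. The hindered alkenylpalladium may be protonated or reduced before it inserts the ring olefin. Palladium hydride may also leave the olefin or walk towards C-2 instead of the carbinol, and the amine base may dehydrate the β-hydroxy ketone of ring C. Fallback: the two C–C bond formations are separated. Setting out from 19, the arylative cyclisation is intercepted by borylation (PdCl2(dppf), B2pin2, KOAc, dioxane, 80 °C) to give alkenyl pinacolboronate F1, in which ring C is closed and C-3 carries boron. F1 is then cyclised by an oxidative boron-Heck reaction with redox relay under base-free divalent-palladium catalysis (Pd(MeCN)2(OTs)2, Cu(OTf)2, O2, DMF, 3 Å molecular sieves, rt), which comes back to the route at 21.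

Step 8. Intermolecular metathesis (oligomerisation) may outrun ring closure, because the branched internal propenyl group is slow to load the catalyst and the ring is ten-membered. Fallback: ring closure is moved onto a terminal olefin. Setting out from 9, ethenolysis (second-generation Hoveyda–Grubbs catalyst, ethylene 5 bar, toluene, 40 °C) gives vinyl arene F2. Zinc-mediated methallylation with 10 as in step 7 gives diene F3, and ring-closing metathesis of F3 under slow addition in 1,2-dichloroethane at 80 °C comes back to the route at 13.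

Step 12. Retro-aldol cleavage or dehydration of the lithium aldolate, or attack of the amide base or the enolate oxygen at the triflate sulfur, may erode the adduct. Fallback: a Lewis-acid aldol in place of the lithium enolate. Setting out from 13, TMSOTf and Et3N (CH2Cl2, 0 °C) give bis(trimethylsilyl) compound F4, the silyl enol ether of the acetyl group with the carbinol as its silyl ether. Mukaiyama aldol addition of F4 to 18 (BF3·OEt2, CH2Cl2, −78 °C) and citric acid work-up comes back to the route at 19.

Further compounds
F1 | step 13 | alkenyl pinacolboronate (ring C closed, boron on C-3, macrocyclic olefin intact) | O=C1CC(O)/C(=C(\c3c(OCOC)cccc3OCOC)B3OC(C)(C)C(C)(C)O3)c2c1c(OCOC)cc1c2[C@H](C)/C=C(C)\CC(O)c2c(OCOC)cccc2O1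
F2 | step 8 | 6-acetyl-2-[(2R)-but-3-en-2-yl]-3-[2-formyl-3-(methoxymethoxy)phenoxy]-5-(methoxymethoxy)phenyl trifluoromethanesulfonate | CC(=O)c1c(OS(=O)(=O)C(F)(F)F)c([C@H](C)C=C)c(Oc2cccc(OCOC)c2C=O)cc1OCOC
F3 | step 8 | 6-acetyl-2-[(2R)-but-3-en-2-yl]-3-[2-(1-hydroxy-3-methylbut-3-en-1-yl)-3-(methoxymethoxy)phenoxy]-5-(methoxymethoxy)phenyl trifluoromethanesulfonate | CC(=O)c1c(OS(=O)(=O)C(F)(F)F)c([C@H](C)C=C)c(Oc2cccc(OCOC)c2C(O)CC(C)=C)cc1OCOC
F4 | step 12 | bis(trimethylsilyl) derivative of 13 (silyl enol ether and silyl ether) | C=C(O[Si](C)(C)C)c1c(OS(=O)(=O)C(F)(F)F)c2c(cc1OCOC)Oc1cccc(OCOC)c1C(O[Si](C)(C)C)C/C(C)=C\[C@H]2C
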